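The target is a C2-symmetric biphenyl in which each benzene ring carries at ring carbon C5 (C5′) a benzylic stereocentre C7 bearing H, CH3 and the chain methylene C8 (side-chain atoms numbered C7, C8, C9 outward). Both C7–H and both C8–C9 bonds are disconnected together: a ligand-controlled copper hydride adds across the two isopropenyl groups of a biaryl dimethyl ether and each primary alkylcopper is trapped by an allyl phosphate, which sets both (S) centres and builds most of each side chain without closing a ring. The precursor, stereocentre-free 4,4′-dimethoxy-2,2′-dimethyl-5,5′-diisopropenylbiphenyl, comes in four steps from a hydroxyacetophenone; cross-metathesis and demethylation finish the route.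

Key step: step 5

Remark (configuration): both side-chain centres of the target are (S) (CIP order aryl > CH2 > CH3 > H); the biaryl axis has only one ortho substituent per ring, is taken to rotate freely at room temperature and needs no descriptor.
Remark (ligand sense): (S)-DTBM-SEGPHOS is written for step 5; the antipode that gives (S) at C7 is to be confirmed on a first small-scale run and the mirror-image ligand used if the sense is opposite.

Step 1
Reactants: 1 1-(2-hydroxy-4-methylphenyl)ethanone
Product: 2 1-(5-bromo-2-hydroxy-4-methylphenyl)ethanone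
Conditions: NBS (1.05 equiv), MeCN, 0 °C → rt
Reagents that add atoms: N-bromosuccinimide, O=C1CCC(=O)N1Br
Why: Electrophilic aromatic bromination goes para to the strongly activating OH, because the only other activated position lies between OH and CH3 and the hydrogen-bonded ketone is not prone to α-bromination without acid.

Step 2
Reactants: 2 1-(5-bromo-2-hydroxy-4-methylphenyl)ethanone
Product: 3 1-(5-bromo-2-methoxy-4-methylphenyl)ethanone
Conditions: MeI (1.5 equiv), K2CO3 (2 equiv), DMF, 40 °C
Reagents that add atoms: iodomethane, CI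
Why: Williamson ether synthesis, in which carbonate deprotonates the hydrogen-bonded phenol and the phenoxide is methylated by SN2 while the aryl bromide and the ketone stay inert.

Step 3
Reactants: 3 1-(5-bromo-2-methoxy-4-methylphenyl)ethanone (two molecules)
Product: 4 5,5′-diacetyl-4,4′-dimethoxy-2,2′-dimethylbiphenyl
Conditions: NiCl2(PPh3)2 (10 mol%), PPh3 (20 mol%), Zn dust (1.5 equiv), Et4NI (1 equiv), THF, 50 °C
Reagents that add atoms: none
Why: Nickel(0)-catalysed reductive homocoupling of an aryl bromide with zinc as terminal reductant (Ullmann-type coupling) tolerates aryl ketones and one ortho-methyl group and joins the two former C–Br carbons.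

Step 4
Reactants: 4 5,5′-diacetyl-4,4′-dimethoxy-2,2′-dimethylbiphenyl
Product: 6 4,4′-dimethoxy-2,2′-dimethyl-5,5′-di(prop-1-en-2-yl)biphenyl, via mono-methylenated keto alkene 5 (not isolated)
Conditions: Ph3PCH3Br (3 equiv), KOtBu (2.9 equiv), THF, 0 °C → reflux
Reagents that add atoms: methyltriphenylphosphonium bromide, C[P+](c1ccccc1)(c1ccccc1)c1ccccc1.[Br-]
Why: Twofold Wittig methylenation of the aryl methyl ketones by the non-stabilised ylide Ph3P=CH2, used in excess so that olefination outruns enolisation of the ortho-methoxy acetophenone units.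

Step 5
Reactants: 6 4,4′-dimethoxy-2,2′-dimethyl-5,5′-di(prop-1-en-2-yl)biphenyl; 7 allyl diethyl phosphate (3 equiv)
Product: 9 5,5′-bis[(2S)-hex-5-en-2-yl]-4,4′-dimethoxy-2,2′-dimethylbiphenyl, via mono-hydroallylated isopropenyl biaryl 8 (not isolated)
Conditions: Cu(OAc)2 (10 mol%), (S)-DTBM-SEGPHOS (11 mol%), (MeO)2MeSiH (5 equiv), LiOtBu (3 equiv), slow addition of 7, THF, rt → 40 °C; then 1 M HCl
Reagents that add atoms: none
Why: Proposed new method: Cu(OAc)2, the bisphosphine and the hydrosilane should give a ligated copper hydride that adds syn across each C7=C8 bond with hydride to C7 and copper to the terminal C8; the primary alkylcopper then displaces phosphate from 7 in an SN2′ allylic substitution to form C8–C9, and LiOtBu together with the silane converts the copper phosphate back into copper hydride. The closest known reaction types are the copper hydride-catalysed enantioselective hydroallylation of vinylarenes with allylic phosphates and the anti-Markovnikov copper hydride hydroboration and hydroamination of 1,1-disubstituted alkenes, in which hydrocupration creates a β-stereocentre; a twofold version on ortho-alkoxy isopropenylarenes with the parent allyl group has not been shown. No ring is closed. Each C7 centre is set in the hydrocupration by the chiral bisphosphine, which selects the alkene face that receives hydride, and because the two remote alkenes react independently the minor sense ends up mainly in the meso diastereomer, so the (S,S) product should be highly enantio-enriched. Regioselectivity (copper at C8, not at the tertiary benzylic C7) is secured by the 1,1-disubstitution, the bulky ligand and the ortho-methoxy group that forces the alkene out of the arene plane. Chemoselectivity for the isopropenylarenes over the new monosubstituted alkenes and over direct reduction of 7 rests on the remaining aryl activation of the substrate alkenes, slow addition of excess 7 and stopping once 8 is consumed.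

Step 6
Reactants: 9 5,5′-bis[(2S)-hex-5-en-2-yl]-4,4′-dimethoxy-2,2′-dimethylbiphenyl; 10 2-methylbut-2-ene (large excess)
Product: 12 4,4′-dimethoxy-2,2′-dimethyl-5,5′-bis[(2S)-6-methylhept-5-en-2-yl]biphenyl, via singly capped hexenyl heptenyl biaryl 11 (not isolated)
Conditions: (H2IMes)Cl2Ru=CH(2-iPrO-C6H4) (5 mol%), 2-methylbut-2-ene/CH2Cl2, 40 °C, sealed tube
Reagents that add atoms: none
Why: Olefin cross-metathesis with a ruthenium N-heterocyclic carbene catalyst in excess 2-methylbut-2-ene turns each monosubstituted alkene into the trisubstituted isopropylidene terminus with loss of propene, the excess partner suppressing self-metathesis and the C7 centres being untouched.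

Step 7
Reactants: 12 4,4′-dimethoxy-2,2′-dimethyl-5,5′-bis[(2S)-6-methylhept-5-en-2-yl]biphenyl
Product: 14 2,2′-dimethyl-5,5′-bis[(2S)-6-methylhept-5-en-2-yl]biphenyl-4,4′-diol, via mono-methyl ether phenol 13 (not isolated)
Conditions: NaSEt (6 equiv), DMF, 130 °C; then 1 M HCl
Reagents that add atoms: none
Why: Nucleophilic demethylation of the aryl methyl ethers by thiolate (SN2 at the methyl carbon) in hot DMF leaves the trisubstituted alkenes and the non-acidic benzylic C7–H centres unchanged, and acidification releases the diphenol.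

Compound list
1 | 1-(2-hydroxy-4-methylphenyl)ethanone | CC(=O)c1ccc(C)cc1O | starting material
2 | 1-(5-bromo-2-hydroxy-4-methylphenyl)ethanone | CC(=O)c1cc(Br)c(C)cc1O | intermediate
3 | 1-(5-bromo-2-methoxy-4-methylphenyl)ethanone | CC(=O)c1cc(Br)c(C)cc1OC | intermediate
4 | 5,5′-diacetyl-4,4′-dimethoxy-2,2′-dimethylbiphenyl | CC(=O)c1cc(-c2cc(C(C)=O)c(OC)cc2C)c(C)cc1OC | intermediate
5 | 1-[4,4′-dimethoxy-2,2′-dimethyl-5′-(prop-1-en-2-yl)biphenyl-5-yl]ethanone | CC(=O)c1cc(-c2cc(C(C)=C)c(OC)cc2C)c(C)cc1OC | intermediate
6 | 4,4′-dimethoxy-2,2′-dimethyl-5,5′-di(prop-1-en-2-yl)biphenyl | Cc1cc(OC)c(C(C)=C)cc1-c1cc(C(C)=C)c(OC)cc1C | intermediate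
7 | allyl diethyl phosphate | C=CCOP(=O)(OCC)OCC | starting material
8 | 5-[(2S)-hex-5-en-2-yl]-4,4′-dimethoxy-2,2′-dimethyl-5′-(prop-1-en-2-yl)biphenyl | Cc1cc(OC)c([C@@H](C)CCC=C)cc1-c1cc(C(C)=C)c(OC)cc1C | intermediate
9 | 5,5′-bis[(2S)-hex-5-en-2-yl]-4,4′-dimethoxy-2,2′-dimethylbiphenyl | Cc1cc(OC)c([C@@H](C)CCC=C)cc1-c1cc([C@@H](C)CCC=C)c(OC)cc1C | intermediate
10 | 2-methylbut-2-ene | CC=C(C)C | starting material
11 | 5-[(2S)-hex-5-en-2-yl]-4,4′-dimethoxy-2,2′-dimethyl-5′-[(2S)-6-methylhept-5-en-2-yl]biphenyl | Cc1cc(OC)c([C@@H](C)CCC=C)cc1-c1cc([C@@H](C)CCC=C(C)C)c(OC)cc1C | intermediate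
12 | 4,4′-dimethoxy-2,2′-dimethyl-5,5′-bis[(2S)-6-methylhept-5-en-2-yl]biphenyl | Cc1cc(OC)c([C@@H](C)CCC=C(C)C)cc1-c1cc([C@@H](C)CCC=C(C)C)c(OC)cc1C | intermediate
13 | 4′-methoxy-2,2′-dimethyl-5,5′-bis[(2S)-6-methylhept-5-en-2-yl]biphenyl-4-ol | Cc1cc(O)c([C@@H](C)CCC=C(C)C)cc1-c1cc([C@@H](C)CCC=C(C)C)c(OC)cc1C | intermediate
14 | 2,2′-dimethyl-5,5′-bis[(2S)-6-methylhept-5-en-2-yl]biphenyl-4,4′-diol | CC(C)=CCC[C@H](C)c1cc(-c2cc([C@@H](C)CCC=C(C)C)c(O)cc2C)c(C)cc1O | target

Total step count: 7
Longest linear sequence: 7 steps (1 → 14)

Steps most likely to fail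

Step 5 (proposed new method). Three processes could undermine it:
- The copper hydride may add to the newly formed monosubstituted alkenes, which would lead to further allylation and chain growth.
- The copper hydride may reduce the allyl phosphate directly and consume the reagent.
- Facial selectivity may be insufficient, leaving meso diastereomer that is unlikely to separate from the (S,S) compound because the centres are remote; preparative HPLC on a chiral phase at 9 or 14 would then be needed.

The fallback sets out from 6 and returns to the route at 9, using known reactions only. Copper-catalysed enantioselective hydroboration of the 1,1-disubstituted aryl alkenes with pinacolborane (CuCl, NaOtBu, DTBM-SEGPHOS, THF, rt) is a known reaction class that places boron on the terminal carbon and sets the β-stereocentre. It should give 4,4′-dimethoxy-2,2′-dimethyl-5,5′-bis[(2S)-1-(4,4,5,5-tetramethyl-1,3,2-dioxaborolan-2-yl)propan-2-yl]biphenyl F1. Oxidation (NaBO3, THF/H2O) should give 5,5′-bis[(2R)-1-hydroxypropan-2-yl]-4,4′-dimethoxy-2,2′-dimethylbiphenyl F2; the descriptor changes only through CIP priority. Appel iodination (I2, PPh3, imidazole, CH2Cl2) should give 5,5′-bis[(2R)-1-iodopropan-2-yl]-4,4′-dimethoxy-2,2′-dimethylbiphenyl F3. Copper-catalysed coupling of the primary iodides with allylmagnesium bromide (Li2CuCl4 catalyst, THF, −20 °C → rt) forms the same C8–C9 bonds and delivers 9.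

Step 6. The twofold cross-metathesis may stall after one terminus or at the 1,2-disubstituted but-2-enyl stage. The diene may also undergo ring-closing or oligomerising self-metathesis, and ruthenium hydride species may cause alkene migration.

The fallback sets out from 9 and returns at 12. Oxidative cleavage of both terminal alkenes (OsO4 catalyst, NaIO4, 2,6-lutidine, dioxane/H2O; Lemieux–Johnson conditions, chosen over ozone because of the electron-rich arenes) should give (4S,4′S)-4,4′-(4,4′-dimethoxy-6,6′-dimethylbiphenyl-3,3′-diyl)dipentanal F4. Wittig olefination with isopropylidenetriphenylphosphorane (iPrPPh3I, n-BuLi, THF, −78 °C → rt) should then give 12.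

Step 3. Hydrodebromination of the ortho-methyl arylnickel intermediate or slow turnover may erode the reductive homocoupling.

The fallback sets out from 3 and returns at 4. Miyaura borylation of half of the bromide (B2pin2, Pd(dppf)Cl2, KOAc, dioxane, 90 °C) should give 1-[2-methoxy-4-methyl-5-(4,4,5,5-tetramethyl-1,3,2-dioxaborolan-2-yl)phenyl]ethanone F5. Suzuki–Miyaura cross-coupling of this boronate with the remaining 3 (Pd(OAc)2/SPhos, K3PO4, toluene/H2O, 90 °C) should give 4.

Further compounds
F1 | step 5 | 4,4′-dimethoxy-2,2′-dimethyl-5,5′-bis[(2S)-1-(4,4,5,5-tetramethyl-1,3,2-dioxaborolan-2-yl)propan-2-yl]biphenyl | Cc1cc(OC)c([C@@H](C)CB2OC(C)(C)C(C)(C)O2)cc1-c1cc([C@@H](C)CB2OC(C)(C)C(C)(C)O2)c(OC)cc1C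
F2 | step 5 | 5,5′-bis[(2R)-1-hydroxypropan-2-yl]-4,4′-dimethoxy-2,2′-dimethylbiphenyl | Cc1cc(OC)c([C@@H](C)CO)cc1-c1cc([C@@H](C)CO)c(OC)cc1C
F3 | step 5 | 5,5′-bis[(2R)-1-iodopropan-2-yl]-4,4′-dimethoxy-2,2′-dimethylbiphenyl | Cc1cc(OC)c([C@@H](C)CI)cc1-c1cc([C@@H](C)CI)c(OC)cc1C
F4 | step 6 | (4S,4′S)-4,4′-(4,4′-dimethoxy-6,6′-dimethylbiphenyl-3,3′-diyl)dipentanal | Cc1cc(OC)c([C@@H](C)CCC=O)cc1-c1cc([C@@H](C)CCC=O)c(OC)cc1C
F5 | step 3 | 1-[2-methoxy-4-methyl-5-(4,4,5,5-tetramethyl-1,3,2-dioxaborolan-2-yl)phenyl]ethanone | CC(=O)c1cc(B2OC(C)(C)C(C)(C)O2)c(C)cc1OC
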